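**Plan**

- Retrosynthetic cuts, in order: C3–CH2CO2Me (peroxycarbenium ion plus silyl ketene acetal); O1–C5 and O2–C3 of the 1,2-dioxolane (enone plus H2O2); the enone C=C bond and its acetyl methyl (olefination, Weinreb ketone synthesis); the C=C bond that joins the phenylpropyl unit (Wittig); the C–CH3 bond at the citronellal aldehyde (Grignard).
- Forward: the chain is built first, (R)-citronellal → methyl ketone → ozonolysis, Wittig, hydrogenation → ketone 9 → E enone 13. The only ring, the 1,2-dioxolane, closes in step 8, and the acetate arm is attached last.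
- Enabling feature: in the dioxolane ring, O1–C5 and O2–C3 flank the C4 methylene just as the β-carbon and the carbonyl carbon flank the α-carbon of a β,β-disubstituted methyl enone, so one molecule of H2O2 can supply both ring oxygens.
- Stereochemistry: side-chain C2′ (R) comes from (R)-citronellal; C5 (S) from the chiral primary amine catalyst in step 8; C3 (R) from attack on the peroxycarbenium ion anti to the long chain in step 10.

Key step: step 8

Remark on the chemistry: the facial sense of a cinchona primary amine on an acyclic β,β-disubstituted enone is not established; the pseudoenantiomer that gives (5S) is chosen by trial.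

**Route**

Step 1
Reactants: 1 (R)-citronellal
Product: 2 (4R)-4,8-dimethylnon-7-en-2-ol (both C2 epimers)
Conditions: MeMgBr, Et2O, 0 °C; then aq. NH4Cl
Reagents that add atoms: methylmagnesium bromide, C[Mg]Br
Why: Grignard 1,2-addition to the unhindered aldehyde is fast at 0 °C and leaves the trisubstituted alkene and the methyl-bearing stereocentre untouched; the new carbinol centre may form as a mixture because step 2 removes it.

Step 2
Reactants: 2 (4R)-4,8-dimethylnon-7-en-2-ol
Product: 3 (4R)-4,8-dimethylnon-7-en-2-one
Conditions: Dess–Martin periodinane, CH2Cl2, rt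
Reagents that add atoms: none
Why: Dess–Martin oxidation converts the secondary alcohol to the methyl ketone under neutral conditions that spare the alkene, and the stereocentre is β to the new carbonyl and cannot epimerise by enolisation.

Step 3
Reactants: 3 (4R)-4,8-dimethylnon-7-en-2-one
Product: 5 (4R)-4-methyl-6-oxoheptanal, via ozonide 4 (not isolated)
Conditions: O3, CH2Cl2, −78 °C; then PPh3, −78 °C to rt
Reagents that add atoms: ozone, [O-][O+]=O
Why: Ozonolysis (Criegee mechanism) cleaves only the electron-rich trisubstituted alkene, the ketone being inert, and PPh3 reduces the ozonide to the aldehyde with loss of acetone.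

Step 4
Reactants: 5 (4R)-4-methyl-6-oxoheptanal; 6 (3-phenylpropyl)triphenylphosphonium bromide
Product: 8 (4R,7Z)-4-methyl-10-phenyldec-7-en-2-one, via phosphorus ylide 7 (not isolated)
Conditions: 6, NaN(SiMe3)2, THF, 0 °C; then 5, −78 °C to rt
Reagents that add atoms: none
Why: Wittig olefination with a salt-free unstabilised ylide is far faster at the aldehyde than at the methyl ketone at −78 °C and should give mainly the Z alkene, whose geometry is irrelevant because step 5 saturates it.

Step 5
Reactants: 8 (4R,7Z)-4-methyl-10-phenyldec-7-en-2-one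
Product: 9 (4R)-4-methyl-10-phenyldecan-2-one
Conditions: H2 (1 atm), Pd/C, EtOAc, rt
Reagents that add atoms: none
Why: Heterogeneous catalytic hydrogenation saturates the disubstituted alkene at 1 atm without touching the ketone or the arene, and no stereocentre is affected.

Step 6
Reactants: 9 (4R)-4-methyl-10-phenyldecan-2-one; 10 diethyl {2-[methoxy(methyl)amino]-2-oxoethyl}phosphonate
Product: 12 (2E,5R)-N-methoxy-N,3,5-trimethyl-11-phenylundec-2-enamide, via sodium phosphonate carbanion 11 (not isolated)
Conditions: 10, NaH, THF, 0 °C; then 9, 0 °C to reflux; E isomer separated on silica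
Reagents that add atoms: none
Why: Horner–Wadsworth–Emmons olefination of the unhindered methyl ketone with the Weinreb amide phosphonate should favour the E isomer (branched CH2 chain trans to the amide), and E and Z amides of this kind are separable by chromatography.

Step 7
Reactants: 12 (2E,5R)-N-methoxy-N,3,5-trimethyl-11-phenylundec-2-enamide
Product: 13 (3E,6R)-4,6-dimethyl-12-phenyldodec-3-en-2-one
Conditions: MeMgBr, THF, 0 °C; then aq. NH4Cl
Reagents that add atoms: methylmagnesium bromide, C[Mg]Br
Why: Weinreb ketone synthesis, in which the magnesium-chelated tetrahedral adduct blocks a second addition and 1,2-attack on the N-methoxy-N-methylamide keeps the trisubstituted alkene and its E geometry.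

Step 8
Reactants: 13 (3E,6R)-4,6-dimethyl-12-phenyldodec-3-en-2-one; 14 hydrogen peroxide
Product: 16 (3RS,5S)-3,5-dimethyl-5-[(2R)-2-methyl-8-phenyloctyl]-1,2-dioxolan-3-ol, via β-hydroperoxy ketone 15 (not isolated)
Conditions: 9-amino-9-deoxy-epi-quinidine or 9-amino-9-deoxy-epi-quinine (20 mol%, whichever gives the 5S dioxolanol), Cl3CCO2H (20 mol%), 50% aq. H2O2 (3–5 equiv), 1,4-dioxane, 30 °C
Reagents that add atoms: none
Why: Proposed new method: the primary amine condenses with the methyl ketone of 13 to an iminium ion, the protonated quinuclidine holds H2O2 by hydrogen bonding and delivers it to one face of the β-carbon (C5), and hydrolysis releases hydroperoxy ketone 15, whose OOH then adds to the C3 carbonyl. The closest known reaction type is the primary-amine (iminium) catalysed asymmetric hydroperoxidation of β-monosubstituted acyclic enones to peroxyhemiketals, together with the epoxidation of β-substituted cyclic enones by the same catalysts, in which a fully substituted C–O centre is also formed at the β-carbon. The 1,2-dioxolane closes by 5-exo-trig attack of the terminal peroxide oxygen on the carbonyl, forming O2–C3 after O1–C5 and taking 15 out of the retro-Michael equilibrium. C5 is set by the catalyst (directed delivery to one enantioface of the E iminium ion) rather than by the remote side-chain centre, while C3 forms as a hemiketal mixture that step 10 erases. The step needs conjugate attack at C5 on a single enantioface and hemiketal closure instead of closure of the hydroperoxy enamine to the epoxy ketone. The unhindered methyl ketone (fast iminium formation and fast hemiketal closure), the single E geometry of 13, the 1,3-spacing of OOH and carbonyl, and the mild, base-free conditions should secure this.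

Step 9
Reactants: 16 (3RS,5S)-3,5-dimethyl-5-[(2R)-2-methyl-8-phenyloctyl]-1,2-dioxolan-3-ol
Product: 17 (3RS,5S)-3-methoxy-3,5-dimethyl-5-[(2R)-2-methyl-8-phenyloctyl]-1,2-dioxolane
Conditions: MeOH, TsOH·H2O (cat.), 3 Å molecular sieves, 0 °C to rt
Reagents that add atoms: methanol, CO
Why: Acid-catalysed exchange of the hemiketal hydroxyl for methoxyl (ketalisation through the oxygen-stabilised peroxycarbenium ion) is the usual behaviour of 1,2-dioxolan-3-ols in methanol; C5 and the side-chain centre are not involved and the C3 mixture is of no consequence.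

Step 10
Reactants: 17 (3RS,5S)-3-methoxy-3,5-dimethyl-5-[(2R)-2-methyl-8-phenyloctyl]-1,2-dioxolane; 18 tert-butyl[(1-methoxyethenyl)oxy]dimethylsilane
Product: 20 methyl 2-[(3R,5S)-3,5-dimethyl-5-[(2R)-2-methyl-8-phenyloctyl]-1,2-dioxolan-3-yl]acetate, via peroxycarbenium ion 19 (not isolated)
Conditions: 18 (2–3 equiv), TiCl4 (1.1 equiv), CH2Cl2, −78 °C
Reagents that add atoms: none
Why: Lewis-acid-mediated substitution of a 3-alkoxy-1,2-dioxolane by a silyl ketene acetal (Mukaiyama-type addition to the peroxycarbenium ion) is a known route to 1,2-dioxolane-3-acetates; the planar cation should be attacked on the ring face anti to the larger C5 substituent, the branched chain, which sets C3 as R, and the minor C3 epimer is removed by chromatography.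

**Compound list**

1 | (R)-citronellal, (3R)-3,7-dimethyloct-6-enal | O=CC[C@H](C)CCC=C(C)C | starting material
2 | (4R)-4,8-dimethylnon-7-en-2-ol (C2 epimers) | CC(O)C[C@H](C)CCC=C(C)C | intermediate
3 | (4R)-4,8-dimethylnon-7-en-2-one | CC(=O)C[C@H](C)CCC=C(C)C | intermediate
4 | (4R)-6-(5,5-dimethyl-1,2,4-trioxolan-3-yl)-4-methylhexan-2-one (ozonide) | CC(=O)C[C@H](C)CCC1OOC(C)(C)O1 | intermediate
5 | (4R)-4-methyl-6-oxoheptanal | CC(=O)C[C@H](C)CCC=O | intermediate
6 | (3-phenylpropyl)triphenylphosphonium bromide | [Br-].C(CCc1ccccc1)[P+](c1ccccc1)(c1ccccc1)c1ccccc1 | starting material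
7 | (3-phenylpropylidene)triphenylphosphorane | C(CCc1ccccc1)=P(c1ccccc1)(c1ccccc1)c1ccccc1 | intermediate
8 | (4R,7Z)-4-methyl-10-phenyldec-7-en-2-one | CC(=O)C[C@H](C)CC/C=C\CCc1ccccc1 | intermediate
9 | (4R)-4-methyl-10-phenyldecan-2-one | CC(=O)C[C@H](C)CCCCCCc1ccccc1 | intermediate
10 | diethyl {2-[methoxy(methyl)amino]-2-oxoethyl}phosphonate | CCOP(=O)(CC(=O)N(C)OC)OCC | starting material
11 | sodium salt of the carbanion of 10 | CCOP(=O)(OCC)[CH-]C(=O)N(C)OC.[Na+] | intermediate
12 | (2E,5R)-N-methoxy-N,3,5-trimethyl-11-phenylundec-2-enamide | CON(C)C(=O)/C=C(\C)C[C@H](C)CCCCCCc1ccccc1 | intermediate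
13 | (3E,6R)-4,6-dimethyl-12-phenyldodec-3-en-2-one | CC(=O)/C=C(\C)C[C@H](C)CCCCCCc1ccccc1 | intermediate
14 | hydrogen peroxide | OO | starting material
15 | (4S,6R)-4-hydroperoxy-4,6-dimethyl-12-phenyldodecan-2-one | CC(=O)C[C@](C)(C[C@H](C)CCCCCCc1ccccc1)OO | intermediate
16 | (3RS,5S)-3,5-dimethyl-5-[(2R)-2-methyl-8-phenyloctyl]-1,2-dioxolan-3-ol | CC1(O)C[C@](C)(C[C@H](C)CCCCCCc2ccccc2)OO1 | intermediate
17 | (3RS,5S)-3-methoxy-3,5-dimethyl-5-[(2R)-2-methyl-8-phenyloctyl]-1,2-dioxolane | COC1(C)C[C@](C)(C[C@H](C)CCCCCCc2ccccc2)OO1 | intermediate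
18 | tert-butyl[(1-methoxyethenyl)oxy]dimethylsilane | C=C(OC)O[Si](C)(C)C(C)(C)C | starting material
19 | (5S)-3,5-dimethyl-5-[(2R)-2-methyl-8-phenyloctyl]-1,2-dioxolan-3-ylium (peroxycarbenium ion) | C[C+]1C[C@](C)(C[C@H](C)CCCCCCc2ccccc2)OO1 | intermediate
20 | methyl 2-[(3R,5S)-3,5-dimethyl-5-[(2R)-2-methyl-8-phenyloctyl]-1,2-dioxolan-3-yl]acetate | COC(=O)C[C@@]1(C)C[C@](C)(C[C@H](C)CCCCCCc2ccccc2)OO1 | target

**Step count**

Total: 10 steps. Longest linear sequence: 10 steps (1 → 20).

**Steps most likely to fail**

Step 8. The iminium ion of a β,β-disubstituted enone may form and turn over slowly. Facial discrimination between the C5 methyl and the CH2 chain may be weak, the more so if E and Z interconvert through the dienamine. The hydroperoxy enamine may also drain into the epoxy ketone. The fallback uses known chemistry, sets out from 13 and returns at 17, and makes the C5–O bond by invertive opening of an oxetane instead of conjugate addition.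
- Reduction of 13 with (R)-2-methyl-CBS-oxazaborolidine and BH3·SMe2 should give (2S,3E,6R)-4,6-dimethyl-12-phenyldodec-3-en-2-ol F1.
- Hydroxyl-directed epoxidation with mCPBA, with the conformation fixed by allylic 1,3-strain against the C4 methyl, should give the threo epoxy alcohol (1S)-1-[(2R,3R)-3-methyl-3-[(2R)-2-methyl-8-phenyloctyl]oxiran-2-yl]ethan-1-ol F2.
- LiAlH4 should open the epoxide at its secondary carbon to (2S,4R,6R)-4,6-dimethyl-12-phenyldodecane-2,4-diol F3.
- Selective sulfonylation of the secondary hydroxyl (TsCl, pyridine) gives (2S,4R,6R)-4-hydroxy-4,6-dimethyl-12-phenyldodecan-2-yl 4-methylbenzenesulfonate F4, which KOtBu closes to (2R,4R)-2,4-dimethyl-2-[(2R)-2-methyl-8-phenyloctyl]oxetane F5.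
- Ethereal H2O2 with TMSOTf should open the oxetane at the tertiary carbon with inversion to (2R,4S,6R)-4-hydroperoxy-4,6-dimethyl-12-phenyldodecan-2-ol F6.
- The hydroperoxide is masked with 2-methoxypropene and PPTS as (2R,4S,6R)-4-[(2-methoxypropan-2-yl)peroxy]-4,6-dimethyl-12-phenyldodecan-2-ol F7, and the carbinol is oxidised with Dess–Martin periodinane to (4S,6R)-4-[(2-methoxypropan-2-yl)peroxy]-4,6-dimethyl-12-phenyldodecan-2-one F8.
- TsOH in MeOH then frees the hydroperoxide, which closes on the ketone and is ketalised to 17.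

Step 10. The silyl ketene acetal may be consumed by TiCl4 before the ketal ionises, the Lewis acid may trigger heterolytic cleavage of the O–O bond, and capture of the cation may not be selective enough for the anti face. The fallback sets out from 17 and returns at 20, and separates C–C bond formation from the ester oxidation level. A bulkier thioester enolate equivalent, 1-(ethylsulfanyl)-1-(trimethylsilyloxy)ethene, is used with TiCl4 in CH2Cl2 at −78 °C and should give S-ethyl 2-[(3R,5S)-3,5-dimethyl-5-[(2R)-2-methyl-8-phenyloctyl]-1,2-dioxolan-3-yl]ethanethioate F9. Thiophilic, non-basic methanolysis with AgO2CCF3 in MeOH then gives 20 without exposing the β-peroxy ester to base.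

Step 4. The basic ylide may enolise the 1,6-keto aldehyde, which then cyclises by intramolecular aldol reaction, and the small keto aldehyde may be lost on concentration. The fallback sets out from 3 and returns at 9, and avoids both the aldehyde and the base. Cross-metathesis of the prenyl-type alkene of 3 with 4-phenylbut-1-ene, using second-generation Grubbs catalyst (H2IMes)(PCy3)Cl2Ru=CHPh in CH2Cl2 at 40 °C, expels 2-methylpropene and should give mainly (4R,7E)-4-methyl-10-phenyldec-7-en-2-one F10. Hydrogenation under the conditions of step 5 then gives 9.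

**Further compounds**

F1 | step 8 | (2S,3E,6R)-4,6-dimethyl-12-phenyldodec-3-en-2-ol | C[C@H](O)/C=C(\C)C[C@H](C)CCCCCCc1ccccc1
F2 | step 8 | (1S)-1-[(2R,3R)-3-methyl-3-[(2R)-2-methyl-8-phenyloctyl]oxiran-2-yl]ethan-1-ol | C[C@H](O)[C@H]1O[C@]1(C)C[C@H](C)CCCCCCc2ccccc2
F3 | step 8 | (2S,4R,6R)-4,6-dimethyl-12-phenyldodecane-2,4-diol | C[C@H](O)C[C@](C)(O)C[C@H](C)CCCCCCc1ccccc1
F4 | step 8 | (2S,4R,6R)-4-hydroxy-4,6-dimethyl-12-phenyldodecan-2-yl 4-methylbenzenesulfonate | C[C@H](OS(=O)(=O)c1ccc(C)cc1)C[C@](C)(O)C[C@H](C)CCCCCCc1ccccc1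
F5 | step 8 | (2R,4R)-2,4-dimethyl-2-[(2R)-2-methyl-8-phenyloctyl]oxetane | C[C@@H]1C[C@@](C)(C[C@H](C)CCCCCCc2ccccc2)O1
F6 | step 8 | (2R,4S,6R)-4-hydroperoxy-4,6-dimethyl-12-phenyldodecan-2-ol | C[C@@H](O)C[C@](C)(C[C@H](C)CCCCCCc1ccccc1)OO
F7 | step 8 | (2R,4S,6R)-4-[(2-methoxypropan-2-yl)peroxy]-4,6-dimethyl-12-phenyldodecan-2-ol | C[C@@H](O)C[C@](C)(C[C@H](C)CCCCCCc1ccccc1)OOC(C)(C)OC
F8 | step 8 | (4S,6R)-4-[(2-methoxypropan-2-yl)peroxy]-4,6-dimethyl-12-phenyldodecan-2-one | CC(=O)C[C@](C)(C[C@H](C)CCCCCCc1ccccc1)OOC(C)(C)OC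
F9 | step 10 | S-ethyl 2-[(3R,5S)-3,5-dimethyl-5-[(2R)-2-methyl-8-phenyloctyl]-1,2-dioxolan-3-yl]ethanethioate | CCSC(=O)C[C@@]1(C)C[C@](C)(C[C@H](C)CCCCCCc2ccccc2)OO1
F10 | step 4 | (4R,7E)-4-methyl-10-phenyldec-7-en-2-one | CC(=O)C[C@H](C)CC/C=C/CCc1ccccc1
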